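At time zero of the epsilon run none of the gas is in solution, and by 15.0 s the readings stand at 40 % left-handed substrate and 47 % right-handed substrate. By 40.0 s the left-handed reading has dropped to 24 %, less than the right-handed 47 %, which has not moved since 15.0 s. By 120 s the left-handed reading is down to 4 %, and the right-handed substrate, at 31 %, is the large amount still to react.

| setting | epsilon | flask |
|---|---|---|
| left-handed substrate | 2.1 M | 1.5 M |
| right-handed substrate | 2.1 M | 1.5 M |
| gas | 54 mM (held) | 54 mM (held) |
| free catalyst | 0.5 mol% | 0.5 mol% |
| remark | run made earlier |  |
| time |  | 2.0 min |

epsilon run (percent of the left-handed substrate and right-handed substrate together charged)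

| time / s | left-handed substrate / % | right-handed substrate / % |
|---|---|---|
| 15.0 | 40 | 47 |
| 40.0 | 24 | 47 |
| 80.0 | 10 | 39 |
| 120 | 4 | 31 |

(scatter of a reading: 1.5 percentage points)

- free catalyst is single-handed; left-handed substrate and right-handed substrate are mirror images of each other, charged as a racemate, each of them at the stated concentration
- at the start none of the gas is in solution
- an excess is the difference of the two amounts in percent of their sum
- an excess is below zero if the other one leads
- no earlier run changes the charge of free catalyst; that part of a forecast is a guess

* part of the left-handed substrate and right-handed substrate charged together that has reacted at 2.0 min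
* excess of left-handed product over right-handed product in the product at 2.0 min
* excess of right-handed substrate over left-handed substrate among what is left of the two at 2.0 min

Each hand is half of the charge, so a reading divided by that half is the fraction of its own charge left. The selectivity factor, the logarithm of the left-handed fraction left divided by the logarithm of the right-handed fraction left, is 6.48 in the epsilon run at 80.0 s. I take that pair because the left-handed reading there, 10 %, stands clear of the scatter of 1.5 percentage points; the pair at 120 s reads 5.28. While that factor holds, the left-handed fraction is the right-handed fraction raised to this power, so the small remainder follows from the large one.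

Both runs load the same mol%, so the flask holds 0.714 of the epsilon catalyst concentration. That the rate follows it is my guess. Scaling the logarithm of the right-handed fraction at 120 s by this leaves 71.1 % of the right-handed charge in the flask, and the power leaves 11.0 % of the left-handed charge. My reckoning is then c 59.0 %, eP 51.0 % and eS 73.2 %.

The forecast, reasoning “so selectivity is about 5”, gave c 57 %, eP 48 % and eS 64 %.

The flask gives c 63.9 %, eP 46.9 % and eS 82.8 %.

    gas ⇌ partner, rate k1*(csat - [partner]) (kL = 1.60 /s)
    partner + catalyst intermediate A → free catalyst + left-handed product (k = 150 /M/s)
    2 partner → homo dimer (k = 1.00 /M/s)
    2 free catalyst ⇌ resting dimer, settled at all times (K = 800 /M)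
    free catalyst + right-handed substrate ⇌ catalyst intermediate B (K = 8.00 /M, k = 3.40 /M/s)
    free catalyst + left-handed substrate ⇌ catalyst intermediate A (K = 13.0 /M, k = 25.0 /M/s)
    partner + catalyst intermediate B → free catalyst + right-handed product (k = 54.0 /M/s)

The flask keeps 66 % of its right-handed charge, less than my 71.1 %. Raised to the power 6.48, that leftover gives 6.77 % of the left-handed charge, and the flask holds 6.2 %. The neighbour charged with 0.12 mol% of free catalyst, everything else as in the flask, reaches c 29.6 %. The same power on its right-handed leftover of 90 % gives 51.7 % left-handed against 50 % in that neighbour, and so an excess of right-handed substrate of 27.0 % against its 28.4 %.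

The earlier runs and the new flask were generated by integration from invented constants, noise included.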